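**Retrosynthetic overview**

- Feature: a 1,2,3-trisubstituted benzene ring in which the amide nitrogen on C2 lies between the oxygen on C1 and the 2-methylpyridin-4-yl ring on C3. A carboxyl carbon can occupy C2 first, steer the pyridyl ring to its only free neighbour, and then be exchanged for nitrogen.
- Disconnections, last to first: the O–CH3 bond (phenol unmasked at the end); the C2–N bond together with the C(=O)–nonyl bond (Curtius shift, isocyanate captured by a nonyl Grignard reagent); the aryl–pyridyl bond (carboxylate-directed C–H arylation).
- Forward: 2-methoxybenzoic acid 1 + 4-bromo-2-methylpyridine 2 → biaryl acid 3; 1-bromononane 4 → Grignard reagent 5; 3 + 5 → (aroyl azide 6, isocyanate 7) → amide 8 → echinoclathrine A 9.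
- No ring is formed: the benzene and pyridine rings are bought intact. The target has no stereocentre.

Key step: step 3

**Route**

Step 1
Reactants: 1 2-methoxybenzoic acid; 2 4-bromo-2-methylpyridine
Product: 3 2-methoxy-6-(2-methylpyridin-4-yl)benzoic acid
Conditions: [RuCl2(p-cymene)]2 (5 mol %), PCy3 (10 mol %), K2CO3 (2.5 equiv), NMP, 100 °C, Ar; then H2O, EtOAc wash, HCl to pH 4–5
Reagents that add atoms: none
Why: Carboxylate-directed ortho C–H arylation: the potassium benzoate binds divalent ruthenium, concerted metalation–deprotonation forms a five-membered ruthenacycle at the only free ortho carbon (the other is blocked by OMe), and oxidative addition of the pyridyl C–Br bond followed by reductive elimination should give the biaryl acid, a reaction type established for ortho-substituted benzoic acids with aryl and heteroaryl bromides.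

Step 2
Reactants: 4 1-bromononane
Product: 5 nonylmagnesium bromide (THF solution, titrated and used directly)
Conditions: Mg (1.2 equiv), cat. I2, THF, 40 °C → rt
Reagents that add atoms: magnesium, [Mg]
Why: Grignard reagent formation by insertion of zerovalent magnesium metal into the unhindered primary C–Br bond.

Step 3
Reactants: 3 2-methoxy-6-(2-methylpyridin-4-yl)benzoic acid; 5 nonylmagnesium bromide
Product: 8 N-[2-methoxy-6-(2-methylpyridin-4-yl)phenyl]decanamide, via aroyl azide 6 (not isolated), via aryl isocyanate 7 (not isolated)
Conditions: (PhO)2P(O)N3 (1.05 equiv), Et3N (1.1 equiv), PhMe–THF, 0 °C → rt; then 85 °C until N2 evolution ends; then 5 (2.3 equiv), −20 → 0 °C; aq NH4Cl, NaHCO3 wash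
Reagents that add atoms: diphenylphosphoryl azide, [N-]=[N+]=NP(=O)(Oc1ccccc1)Oc1ccccc1
Why: The triethylammonium carboxylate of 3 attacks phosphorus of the azide reagent, and the acyl phosphate so formed is attacked at the carbonyl by the released azide to give 6; on warming, 6 loses N2 while the aryl group shifts from carbon to nitrogen in one concerted event (Curtius rearrangement), so nitrogen arrives at exactly the ring carbon that held the carboxyl group, between the methoxy group and the pyridyl ring. The nonyl Grignard reagent then adds to the central carbon of isocyanate 7 (the known addition of organomagnesium reagents to hindered isocyanates) to give a magnesium amidate, and protonation gives the secondary amide, so the crowded amide is made by C–C bond formation and not by acylating a flanked aniline. No ring closes and no stereocentre is created. The step needs chemoselectivity: at 0 °C or below the isocyanate carbon is far more electrophilic than the pyridine ring or the aryl methyl ether, and the anionic amidate should refuse a second equivalent, so a single addition is expected. One equivalent of 5 is knowingly spent on the proton of the triethylammonium diphenyl phosphate left from azide formation (giving nonane), hence 2.3 equiv. The two ortho substituents should twist the carbonyl out of conjugation and so ease the rearrangement, and should shield 7 against trimerisation and urea formation before the capture.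

Step 4
Reactants: 8 N-[2-methoxy-6-(2-methylpyridin-4-yl)phenyl]decanamide
Product: 9 echinoclathrine A, N-[2-hydroxy-6-(2-methylpyridin-4-yl)phenyl]decanamide
Conditions: BBr3 (5 equiv), CH2Cl2, −78 °C → rt; then H2O, aq NaHCO3, 0 °C
Reagents that add atoms: none
Why: Lewis-acid O-demethylation of an aryl methyl ether: boron binds the ether oxygen, bromide displaces the methyl group by SN2 and the aryloxyborane is hydrolysed on work-up, the excess reagent allowing for the equivalents held by the pyridine nitrogen and the amide oxygen, which like the picoline methyl group should emerge unchanged.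

**Compound list**

1 | 2-methoxybenzoic acid | COc1ccccc1C(=O)O | starting material
2 | 4-bromo-2-methylpyridine | Cc1cc(Br)ccn1 | starting material
3 | 2-methoxy-6-(2-methylpyridin-4-yl)benzoic acid | COc1cccc(-c2ccnc(C)c2)c1C(=O)O | intermediate
4 | 1-bromononane | CCCCCCCCCBr | starting material
5 | nonylmagnesium bromide | CCCCCCCCC[Mg]Br | intermediate
6 | 2-methoxy-6-(2-methylpyridin-4-yl)benzoyl azide | COc1cccc(-c2ccnc(C)c2)c1C(=O)N=[N+]=[N-] | intermediate
7 | 4-(2-isocyanato-3-methoxyphenyl)-2-methylpyridine | COc1cccc(-c2ccnc(C)c2)c1N=C=O | intermediate
8 | N-[2-methoxy-6-(2-methylpyridin-4-yl)phenyl]decanamide | CCCCCCCCCC(=O)Nc1c(OC)cccc1-c1ccnc(C)c1 | intermediate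
9 | echinoclathrine A (N-[2-hydroxy-6-(2-methylpyridin-4-yl)phenyl]decanamide) | CCCCCCCCCC(=O)Nc1c(O)cccc1-c1ccnc(C)c1 | target

**Step count**

Total: 4 steps. Longest linear sequence: 3 steps (steps 1, 3 and 4); step 2 is a one-step side branch.

**Steps most likely to fail**

1. Step 3. Azide transfer onto the crowded mixed anhydride may be slow, so that isocyanate formed early is diverted (carbamoyl azide or urea formation), or the organomagnesium reagent may be consumed by the salts in the flask before it reaches the isocyanate carbon. Fallback, setting out from 3 and returning at 8: the amide is made by N-acylation instead of organometallic capture. Acid 3 is carried through the same azide formation and rearrangement (6, then 7), but the isocyanate is hydrolysed in the flask with 2 M HCl in THF at 60 °C, the carbamic acid losing CO2, to give 2-methoxy-6-(2-methylpyridin-4-yl)aniline F1 after basification. F1 is then acylated with decanoyl chloride (CCCCCCCCCC(=O)Cl), pyridine and catalytic DMAP in CH2Cl2 at 40 °C to give 8.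

2. Step 1. The pyridine nitrogen of 2 or of the product may bind ruthenium and stall the catalytic cycle, and the crowded benzoate may undergo protodecarboxylation at 100 °C. Fallback, setting out from 1 and returning at 3: the biaryl bond is made by cross-coupling of a pre-halogenated acid. Carboxylate-directed ortho-lithiation of 1 with s-BuLi/TMEDA (2.2 equiv) in THF at −78 °C, which removes the proton next to the carboxylate and not the one next to the methoxy group, followed by an I2 quench, should give 2-iodo-6-methoxybenzoic acid F2. Suzuki–Miyaura coupling of F2 with bought 2-methyl-4-(4,4,5,5-tetramethyl-1,3,2-dioxaborolan-2-yl)pyridine (Cc1cc(B2OC(C)(C)C(C)(C)O2)ccn1) under PdCl2(dppf), K2CO3, dioxane–H2O, 90 °C, then acidification to pH 4–5, should give 3.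

3. Step 4. Ether cleavage may stay incomplete because the Lewis acid is held at the pyridine nitrogen and the amide oxygen, and prolonged acid exposure may cause cyclodehydration of the ortho-hydroxy anilide to a benzoxazole. Fallback, setting out from 2 and returning at 9: the phenol is carried as a benzyl ether and released by hydrogenolysis.
   - Bought 2-(benzyloxy)benzoic acid (O=C(O)c1ccccc1OCc1ccccc1) is arylated with 2 under the conditions of step 1 to give 2-(benzyloxy)-6-(2-methylpyridin-4-yl)benzoic acid F3.
   - Under the conditions of step 3, F3 passes through 2-(benzyloxy)-6-(2-methylpyridin-4-yl)benzoyl azide F4 and 4-[3-(benzyloxy)-2-isocyanatophenyl]-2-methylpyridine F5, and capture with 5 gives N-[2-(benzyloxy)-6-(2-methylpyridin-4-yl)phenyl]decanamide F6.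
   - Hydrogenolysis of F6 (H2 at 1 atm, 10% Pd/C, EtOH–AcOH, rt; the acid protonates the pyridine so that it does not poison the catalyst) should give 9.

**Further compounds**

F1 | step 3 | 2-methoxy-6-(2-methylpyridin-4-yl)aniline | COc1cccc(-c2ccnc(C)c2)c1N
F2 | step 1 | 2-iodo-6-methoxybenzoic acid | COc1cccc(I)c1C(=O)O
F3 | step 4 | 2-(benzyloxy)-6-(2-methylpyridin-4-yl)benzoic acid | Cc1cc(-c2cccc(OCc3ccccc3)c2C(=O)O)ccn1
F4 | step 4 | 2-(benzyloxy)-6-(2-methylpyridin-4-yl)benzoyl azide | Cc1cc(-c2cccc(OCc3ccccc3)c2C(=O)N=[N+]=[N-])ccn1
F5 | step 4 | 4-[3-(benzyloxy)-2-isocyanatophenyl]-2-methylpyridine | Cc1cc(-c2cccc(OCc3ccccc3)c2N=C=O)ccn1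
F6 | step 4 | N-[2-(benzyloxy)-6-(2-methylpyridin-4-yl)phenyl]decanamide | CCCCCCCCCC(=O)Nc1c(OCc2ccccc2)cccc1-c1ccnc(C)c1
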